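## Retrosynthetic overview

1. The two acetate C–O bonds are made last with an enzyme that ignores phenols. The immediate precursor is therefore the free phenolic (2R,3R)-diol, and no separate phenol deprotection is needed.
2. The diol comes from a trans-(3R,4R)-dibenzylbutyrolactone, where LiAlH4 opens the ring and removes the phenol pivalate in one operation. That lactone comes from an (R)-β-benzyl-γ-butyrolactone and veratryl bromide, with anti alkylation setting the second stereocentre.
3. Key disconnection: the ring CH2–O bond of the β-benzyl lactone leads back to a prochiral 3-benzylcyclobutanone. A catalytic desymmetrising oxygen insertion forms this C–O bond and sets the first stereocentre.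
4. The cyclobutanone comes from a [2+2] cycloaddition of dichloroketene with O-pivaloyl methoxyeugenol.
5. Ring order: cyclobutanone (step 2), then γ-lactone by O-insertion (step 3), then ring opening (step 5). Both arenes are bought.

Assumption: the sense of induction of the new catalyst in step 3 cannot be predicted. Both antipodes are equally available from (R)- or (S)-BINOL, and the one that gives the (R)-lactone is used.

## Route

Step 1
Reactants: 1 4-allyl-2,6-dimethoxyphenol (methoxyeugenol)
Product: 2 4-allyl-2,6-dimethoxyphenyl pivalate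
Conditions: PivCl (1.2 equiv), Et3N (1.5 equiv), DMAP (5 mol %), CH2Cl2, 0 °C → rt
Reagents that add atoms: pivaloyl chloride, CC(C)(C)C(=O)Cl
Why: DMAP-catalysed O-acylation of the phenol gives a pivalate that masks the oxidisable syringyl OH through steps 2–4, is too hindered (two ortho OMe groups plus t-Bu) for amide bases or enolates to attack, and needs no removal step because LiAlH4 cleaves it in step 5.

Step 2
Reactants: 2 4-allyl-2,6-dimethoxyphenyl pivalate; 3 trichloroacetyl chloride
Product: 6 3-[3,5-dimethoxy-4-(pivaloyloxy)benzyl]cyclobutan-1-one (achiral), via dichloroketene 4 (not isolated), via racemic gem-dichlorocyclobutanone adduct 5 (not isolated)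
Conditions: Zn–Cu, Et2O–DME (10:1), 3 (2 equiv) added over 2 h, reflux; then AcOH and fresh Zn dust, same flask, rt → 40 °C
Reagents that add atoms: none
Why: This is a ketene–alkene [2+2] cycloaddition in which zinc makes electrophilic dichloroketene, which adds regiospecifically to the terminal alkene (carbonyl carbon to the CH2 terminus, well precedented for methoxylated allylarenes); adding AcOH then lets the same metal carry out the reductive dechlorination, and because 6 has a mirror plane the racemic centre of 5 does not matter.

Step 3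
Reactants: 6 3-[3,5-dimethoxy-4-(pivaloyloxy)benzyl]cyclobutan-1-one
Product: 8 (R)-4-[3,5-dimethoxy-4-(pivaloyloxy)benzyl]dihydrofuran-2(3H)-one, via Criegee hydroperoxy hemiketal 7 (not isolated)
Conditions: IDP catalyst (5 mol %, the antipode that gives (R)-lactone 8; C2-symmetric imidodiphosphoric acid built from two 3,3′-bis(2,4,6-triethylphenyl)-BINOL units), 30 % aq H2O2 (1.5 equiv), CHCl3, −40 °C, 36 h
Reagents that add atoms: hydrogen peroxide, OO
Why: Proposed new method: a desymmetrising Baeyer–Villiger oxidation run in the narrow pocket of a confined imidodiphosphoric acid instead of an open BINOL phosphoric acid; the bifunctional P(=O)–NH–P(=O) site protonates the strained ketone while accepting the proton of H2O2, so adduct 7 forms and is held by two hydrogen bonds inside the pocket; with the long benzyl arm forced out through the pocket mouth, only one of the two enantiotopic ring CH2 groups can lie antiperiplanar to the O–O bond, and its 1,2-shift to oxygen (driven by ring-strain release, hence fast at −40 °C with arene and pivalate untouched) forms the CH2–O bond and fixes C4 as R; the closest known reaction types are the chiral phosphoric acid/H2O2 Baeyer–Villiger desymmetrisation of 3-substituted cyclobutanones (good for 3-aryl, only moderate for flexible 3-benzyl groups) and confined-acid sulfoxidation with aqueous H2O2.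

Step 4
Reactants: 8 (R)-4-[3,5-dimethoxy-4-(pivaloyloxy)benzyl]dihydrofuran-2(3H)-one; 9 3,4-dimethoxybenzyl bromide (veratryl bromide)
Product: 11 (3R,4R)-3-(3,4-dimethoxybenzyl)-4-[3,5-dimethoxy-4-(pivaloyloxy)benzyl]dihydrofuran-2(3H)-one, via lithium enolate 10 (not isolated)
Conditions: LiHMDS (1.05 equiv), THF, −78 °C, 45 min; 9 (1.2 equiv), DMPU, −78 → −30 °C
Reagents that add atoms: none
Why: In this lactone enolate alkylation (SN2) the benzylic bromide approaches the planar enolate anti to the C4 substituent, giving the trans (3R,4R) product with dr ≥ 95:5 as is standard for dibenzylbutyrolactone lignans, and the non-nucleophilic base leaves the pivalate intact.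

Step 5
Reactants: 11 (3R,4R)-3-(3,4-dimethoxybenzyl)-4-[3,5-dimethoxy-4-(pivaloyloxy)benzyl]dihydrofuran-2(3H)-one
Product: 12 (2R,3R)-2-(3,4-dimethoxybenzyl)-3-(4-hydroxy-3,5-dimethoxybenzyl)butane-1,4-diol
Conditions: LiAlH4 (3 equiv), THF, 0 °C → reflux 1 h; aq Rochelle salt work-up
Reagents that add atoms: none
Why: Hydride reduction of both esters opens the lactone to the 1,4-diol and cleaves the aryl pivalate to the phenol in the same operation, and because hydride addition is much faster than enolisation neither stereocentre is disturbed.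

Step 6
Reactants: 12 (2R,3R)-2-(3,4-dimethoxybenzyl)-3-(4-hydroxy-3,5-dimethoxybenzyl)butane-1,4-diol
Product: 13 Justin C, (2R,3R)-2-(3,4-dimethoxybenzyl)-3-(4-hydroxy-3,5-dimethoxybenzyl)butane-1,4-diyl diacetate
Conditions: Novozym 435 (immobilised CAL-B), vinyl acetate (6 equiv), MTBE–THF (4:1), 40 °C
Reagents that add atoms: vinyl acetate, C=COC(C)=O
Why: In this lipase-catalysed irreversible transesterification the acyl-enzyme transfers acetyl to primary aliphatic OH groups but not to phenols (here also hindered by two ortho OMe groups), the enol leaving group tautomerises so the reaction runs to the diacetate, and the neutral conditions avoid both cyclodehydration to the tetrahydrofuran and any change at the stereocentres.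

## Compound list

1 | 4-allyl-2,6-dimethoxyphenol (methoxyeugenol) | C=CCc1cc(OC)c(O)c(OC)c1 | starting material
2 | 4-allyl-2,6-dimethoxyphenyl pivalate | C=CCc1cc(OC)c(OC(=O)C(C)(C)C)c(OC)c1 | intermediate
3 | trichloroacetyl chloride | O=C(Cl)C(Cl)(Cl)Cl | starting material
4 | dichloroketene | O=C=C(Cl)Cl | intermediate
5 | 2,2-dichloro-3-[3,5-dimethoxy-4-(pivaloyloxy)benzyl]cyclobutan-1-one (racemic) | O=C1CC(Cc2cc(OC)c(OC(=O)C(C)(C)C)c(OC)c2)C1(Cl)Cl | intermediate
6 | 3-[3,5-dimethoxy-4-(pivaloyloxy)benzyl]cyclobutan-1-one (achiral) | O=C1CC(Cc2cc(OC)c(OC(=O)C(C)(C)C)c(OC)c2)C1 | intermediate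
7 | 1-hydroperoxy-3-[3,5-dimethoxy-4-(pivaloyloxy)benzyl]cyclobutan-1-ol (Criegee adduct) | OOC1(O)CC(Cc2cc(OC)c(OC(=O)C(C)(C)C)c(OC)c2)C1 | intermediate
8 | (R)-4-[3,5-dimethoxy-4-(pivaloyloxy)benzyl]dihydrofuran-2(3H)-one | O=C1C[C@@H](Cc2cc(OC)c(OC(=O)C(C)(C)C)c(OC)c2)CO1 | intermediate
9 | 3,4-dimethoxybenzyl bromide | COc1ccc(CBr)cc1OC | starting material
10 | lithium enolate of 8 (C4 R) | [Li+].[O-]C1=C[C@@H](Cc2cc(OC)c(OC(=O)C(C)(C)C)c(OC)c2)CO1 | intermediate
11 | (3R,4R)-3-(3,4-dimethoxybenzyl)-4-[3,5-dimethoxy-4-(pivaloyloxy)benzyl]dihydrofuran-2(3H)-one (trans) | O=C1[C@H](Cc2ccc(OC)c(OC)c2)[C@@H](Cc3cc(OC)c(OC(=O)C(C)(C)C)c(OC)c3)CO1 | intermediate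
12 | (2R,3R)-2-(3,4-dimethoxybenzyl)-3-(4-hydroxy-3,5-dimethoxybenzyl)butane-1,4-diol | COc1ccc(C[C@@H](CO)[C@H](CO)Cc2cc(OC)c(O)c(OC)c2)cc1OC | intermediate
13 | Justin C | COc1ccc(C[C@@H](COC(C)=O)[C@H](COC(C)=O)Cc2cc(OC)c(O)c(OC)c2)cc1OC | target

## Step count and risks

Total step count: 6. Longest linear sequence: 6 (1 → 2 → 6 → 8 → 11 → 12 → 13).

**Most likely to fail, first: step 3 (the proposed new step).**
- Risk: the confined pocket may slow the reaction or give insufficient ee for the remote, flexible benzyl group.
- Fallback: known chemistry that desymmetrises by deprotonation and C=C cleavage instead of oxygen insertion. It sets out from 6 and comes back at 8.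
- Cyclobutanone 6 is deprotonated enantioselectively with lithium bis(1-phenylethyl)amide (the appropriate antipode) in THF at −100 °C, with Et3SiCl present as an in-situ quench. This gives the (R)-triethylsilyl enol ether F1.
- Ozonolysis of the enol ether double bond (CH2Cl2–MeOH, −78 °C) with NaBH4 work-up gives the (R)-hydroxy acid F2, which closes to lactone 8 on acidification.

**Second: step 4.**
- Risk: veratryl bromide is labile, and over-alkylation or attack of the enolate on the pivalate could lower the yield.
- Fallback: an aldol–hydrogenolysis sequence that uses a stable aldehyde electrophile. It sets out from 8 and comes back at 11.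
- The same LiHMDS enolate is treated at −78 °C with 3,4-dimethoxybenzaldehyde to give the trans aldol adduct F3, as both carbinol epimers.
- The benzylic C–OH bond of F3 is then hydrogenolysed (H2, Pd/C, AcOH, cat. HClO4) to give 11.

**Third: step 6.**
- Risk: the bulky β-branched primary alcohols may be poor lipase substrates, so the reaction could stall before the diacetate.
- Fallback: exhaustive acylation followed by selective unmasking. It sets out from 12 and comes back at 13.
- Ac2O/pyridine/DMAP converts 12 into the triacetate F4.
- Brief aminolysis with pyrrolidine (1.1 equiv, CH2Cl2, 0 °C) removes only the far more electrophilic aryl acetate and leaves the two alkyl acetates, giving 13.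

## Further compounds

F1 | step 3 | (R)-2,6-dimethoxy-4-{[3-(triethylsilyloxy)cyclobut-2-en-1-yl]methyl}phenyl pivalate | CC[Si](CC)(CC)OC1=C[C@H](Cc2cc(OC)c(OC(=O)C(C)(C)C)c(OC)c2)C1
F2 | step 3 | (R)-3-(hydroxymethyl)-4-[3,5-dimethoxy-4-(pivaloyloxy)phenyl]butanoic acid | OC(=O)C[C@@H](Cc1cc(OC)c(OC(=O)C(C)(C)C)c(OC)c1)CO
F3 | step 4 | (3S,4R)-3-[(3,4-dimethoxyphenyl)(hydroxy)methyl]-4-[3,5-dimethoxy-4-(pivaloyloxy)benzyl]dihydrofuran-2(3H)-one (trans ring, both carbinol epimers) | O=C1[C@H](C(O)c2ccc(OC)c(OC)c2)[C@@H](Cc3cc(OC)c(OC(=O)C(C)(C)C)c(OC)c3)CO1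
F4 | step 6 | (2R,3R)-2-(4-acetoxy-3,5-dimethoxybenzyl)-3-(3,4-dimethoxybenzyl)butane-1,4-diyl diacetate | COc1ccc(C[C@@H](COC(C)=O)[C@H](COC(C)=O)Cc2cc(OC)c(OC(C)=O)c(OC)c2)cc1OC
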